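**Plan**

Numbering: cyclopentane = C1 (CH2), C2 (CH bearing isopropenyl), C3 (CH2), C4 (CH–O-senecioyl), C5 (spiro). Ring A = C5, C6 (=C–CH3), C7 (=CH), C8 (C=O), C9 (CH–OAc), C10 (CH–CH3). C11 is the central isopropenyl carbon.
Enabling feature: C11 sits on C2 next to the ring bond C2–C3, so the cyclopentane can be read as a contracted cyclohexane (ring B: C5–C1–C2–C11–C3–C4) in which C11 was a ring member. The 1,3-trans pair C2/C4, awkward on a five-membered ring, then depends only on alkene face and chair shape in ring B.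
Cuts, in retrosynthetic order: C9–OAc, the C4–O acyl bond, C6–CH3 (with carbonyl transposition C8 to C6), C11=CH2, then C2–C3 (restoring C3–C11), C2=C11, C3–C4, C1–C5 and C4–C5.
Forward: ring A comes with 5-methylcyclohexane-1,3-dione. C4, C1 and the C3/C11 unit are attached around C5 in turn. Ring B is closed by metathesis, dihydroxylated and contracted to the cyclopentane, and ring A is then transposed and the two esters are added.
Stereochemistry: C10 by resolution of the vinylogous ester. C5 by allylation anti to the C10 methyl. C4 by non-chelated addition to the C4 aldehyde. The C2/C11 diol by osmylation of the ring-B face away from C10 and C4–O. C2 of the cyclopentane by inversion in the 1,2-shift. C9 by acetoxylation trans to the C10 methyl.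

Key step: step 10

Remark: carbinol 15 forms as a mixture at C6 and is drawn without configuration there, because that carbon becomes trigonal in the same flask. The absolute configuration of resolved 3 is taken to be assigned chiroptically before it is carried on.

**Step 1**
Reactants: 1 5-methylcyclohexane-1,3-dione
Product: 2 (±)-5-methyl-3-(2-methylpropoxy)cyclohex-2-en-1-one
Conditions: i-BuOH, p-TsOH·H2O (cat.), toluene, reflux, Dean–Stark
Reagents that add atoms: 2-methylpropan-1-ol, CC(C)CO
Why: Acid-catalysed enol etherification of a cyclic 1,3-dione (vinylogous Fischer esterification) is driven by azeotropic removal of water; differentiating the two carbonyl carbons makes C10 stereogenic, so 2 forms as a racemate.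

**Step 2**
Reactants: 2 (±)-5-methyl-3-(2-methylpropoxy)cyclohex-2-en-1-one
Product: 3 (S)-5-methyl-3-(2-methylpropoxy)cyclohex-2-en-1-one
Conditions: preparative SFC, amylose tris(3,5-dimethylphenylcarbamate) phase, CO2/i-PrOH
Reagents that add atoms: none
Why: Chromatographic resolution on a chiral stationary phase is routine for small UV-active enones and makes C10 the single source of absolute configuration, while the unwanted enantiomer can be hydrolysed with dilute acid to achiral 1 and sent through step 1 again.

**Step 3**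
Reactants: 3 (S)-5-methyl-3-(2-methylpropoxy)cyclohex-2-en-1-one
Product: 4 (5S,6Z)-6-(hydroxymethylidene)-5-methyl-3-(2-methylpropoxy)cyclohex-2-en-1-one
Conditions: LiN(iPr)2, THF, −78 °C; HCO2CH2CF3, −78 to 0 °C; cold 1 M HCl to pH 5
Reagents that add atoms: 2,2,2-trifluoroethyl formate, O=COCC(F)(F)F
Why: Kinetic deprotonation of a 3-alkoxyenone occurs at the α′ carbon (C5), and the cross-conjugated enolate undergoes a Claisen-type C-formylation with the activated formate, the product resting as the hydrogen-bonded Z-hydroxymethylene tautomer in which C5 is trigonal.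

**Step 4**
Reactants: 4 (5S,6Z)-6-(hydroxymethylidene)-5-methyl-3-(2-methylpropoxy)cyclohex-2-en-1-one; 5 allyl methyl carbonate
Product: 6 (1R,6S)-6-methyl-4-(2-methylpropoxy)-2-oxo-1-(prop-2-en-1-yl)cyclohex-3-ene-1-carbaldehyde (allyl trans and formyl cis to the methyl group)
Conditions: Pd(PPh3)4 (5 mol %), THF, 23 °C
Reagents that add atoms: allyl methyl carbonate (5), C=CCOC(=O)OC
Why: Tsuji–Trost allylation: methoxide released from the carbonate deprotonates the acidic β-keto aldehyde, the soft enolate attacks at carbon the π-allyl complex formed from zerovalent palladium (O-allylation is reversible here), and because A(1,3) strain with the exocyclic C4 forces the C10 methyl axial, C1 arrives on the opposite face and sets the quaternary C5.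

**Step 5**
Reactants: 6 (1R,6S)-6-methyl-4-(2-methylpropoxy)-2-oxo-1-(prop-2-en-1-yl)cyclohex-3-ene-1-carbaldehyde; 7 4,4,5,5-tetramethyl-2-(2-methylprop-2-en-1-yl)-1,3,2-dioxaborolane
Product: 8 (5S,6R)-6-[(1S)-1-hydroxy-3-methylbut-3-en-1-yl]-5-methyl-3-(2-methylpropoxy)-6-(prop-2-en-1-yl)cyclohex-2-en-1-one
Conditions: toluene, 23 °C; then H2O
Reagents that add atoms: methallylboronic acid pinacol ester (7), C=C(C)CB1OC(C)(C)C(C)(C)O1
Why: Allylboration of an aldehyde through a closed six-membered transition state without a chelating metal: whether the C6 acyl group stands perpendicular to the formyl group (polar Felkin–Anh) or anti to its dipole (Cornforth), the reagent passes the C1 methylene rather than the C10 methine, which should set C4 as S, and the vinylogous ester carbonyl is too weak an electrophile to compete.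

**Step 6**
Reactants: 8 (5S,6R)-6-[(1S)-1-hydroxy-3-methylbut-3-en-1-yl]-5-methyl-3-(2-methylpropoxy)-6-(prop-2-en-1-yl)cyclohex-2-en-1-one
Product: 9 (5S,6R)-6-[(1S)-1-(tert-butyldimethylsilyloxy)-3-methylbut-3-en-1-yl]-5-methyl-3-(2-methylpropoxy)-6-(prop-2-en-1-yl)cyclohex-2-en-1-one
Conditions: TBSOTf, 2,6-lutidine, CH2Cl2, −78 to 0 °C
Reagents that add atoms: tert-butyldimethylsilyl triflate, CC(C)(C)[Si](C)(C)OS(=O)(=O)C(F)(F)F
Why: Silylation of a hindered secondary alcohol with the silyl triflate and a non-nucleophilic base blocks retro-aldol cleavage of C4–C5 and touches no stereocentre.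

**Step 7**
Reactants: 9 (5S,6R)-6-[(1S)-1-(tert-butyldimethylsilyloxy)-3-methylbut-3-en-1-yl]-5-methyl-3-(2-methylpropoxy)-6-(prop-2-en-1-yl)cyclohex-2-en-1-one
Product: 10 (4S,5R,10S)-spiro[5.5]undecadienone: ring B C5–C1H2–C2H=C11(CH3)–C3H2–C4H(OTBS) spiro-fused at C5 to ring A C5–C6(=O)–C7H=C8(OiBu)–C9H2–C10H(CH3)
Conditions: second-generation Grubbs catalyst (5 mol %), CH2Cl2 (5 mM), 40 °C
Reagents that add atoms: none
Why: Ring-closing metathesis of a monosubstituted with a 1,1-disubstituted alkene closes ring B as a trisubstituted cyclohexene, helped by the quaternary C5, while the push–pull C7=C8 bond does not engage the ruthenium carbene.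

**Step 8**
Reactants: 10 (4S,5R,10S)-spiro[5.5]undecadienone
Product: 11 (2R,4S,5R,10S,11S)-cis-diol: ring B C5–C1H2–C2H(OH)–C11(CH3)(OH)–C3H2–C4H(OTBS), both hydroxyls on the face that carries C6 and opposite to C10 and OTBS
Conditions: OsO4 (5 mol %), NMO, acetone/H2O, 23 °C
Reagents that add atoms: osmium tetroxide, O=[Os](=O)(=O)=O; N-methylmorpholine N-oxide, C[N+]1([O-])CCOCC1; water, O
Why: Upjohn dihydroxylation (suprafacial [3+2] addition of OsO4): the isolated C2=C11 alkene is more electron-rich than the push–pull C7=C8 bond, and the lower face of ring B always carries an axial group (the C10 branch in one half-chair, the silyloxy group in the other) whereas the upper face is free in the half-chair with C10 axial, so both oxygens should arrive anti to C10 and C4–O and set C2 (R) and C11 (S).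

**Step 9**
Reactants: 11 (2R,4S,5R,10S,11S)-cis-diol
Product: 12 (2R,4S,5R,10S,11S)-C2 methanesulfonate of diol 11 (C11 hydroxyl free)
Conditions: MsCl, Et3N, CH2Cl2, −20 to 0 °C
Reagents that add atoms: methanesulfonyl chloride, CS(=O)(=O)Cl
Why: Selective mesylation: the equatorial secondary C2 hydroxyl is sulfonylated far faster than the tertiary C11 hydroxyl, and since no C–O bond is broken C2 and C11 stay as set.

**Step 10**
Reactants: 12 (2R,4S,5R,10S,11S)-C2 methanesulfonate
Product: 13 (2R,4S,5R,10S)-2-acetyl-4-(tert-butyldimethylsilyloxy)-10-methyl-8-(2-methylpropoxy)spiro[4.5]dec-7-en-6-one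
Conditions: LiClO4, CaCO3, THF, 55 °C
Reagents that add atoms: none
Why: Lithium-assisted ionisation of the C2–OMs bond is concerted with the shift of the antiperiplanar C11–C3 σ bond to C2, and the C11 hydroxyl collapses to a carbonyl group, so C11 leaves the ring as the acetyl carbon while CaCO3 takes up the acid. The closest known reaction type is the semipinacol ring contraction of cyclohexane-1,2-diol monosulfonates to acylcyclopentanes. The cyclopentane C1–C2–C3–C4–C5 is closed not by a cyclisation but by this suprafacial 1,2-alkyl shift, which forms C2–C3 as C3–C11 breaks (six-to-five contraction). The only new stereocentre, C2, arises with inversion because C3 enters at the rear of the C2–O bond, so the R carbinol of step 8 is translated into an acetyl group trans to C4–O. The step needs ring-bond migration rather than methyl migration, elimination or epoxide closure: the chair with equatorial OMs, axial C11–OH, equatorial OTBS and axial C10 is the only reasonable one (the flipped chair has syn-diaxial CH3/OTBS and OMs/C6 pairs), in it only C11–C3 is both antiperiplanar to the leaving group and backed by the oxygen lone pair, and a cis-diol derivative cannot close to an epoxide. The neutral buffered medium spares the silyl ether and the vinylogous ester and does not enolise the new methyl ketone, so C2 is not scrambled.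

**Step 11**
Reactants: 13 (2R,4S,5R,10S)-2-acetyl-4-(tert-butyldimethylsilyloxy)-10-methyl-8-(2-methylpropoxy)spiro[4.5]dec-7-en-6-one
Product: 14 (2R,4S,5R,10S)-4-(tert-butyldimethylsilyloxy)-10-methyl-8-(2-methylpropoxy)-2-(prop-1-en-2-yl)spiro[4.5]dec-7-en-6-one
Conditions: Ph3PCH3Br, KN(SiMe3)2, THF, 0 °C; then 13, −78 to 0 °C
Reagents that add atoms: methyltriphenylphosphonium bromide, C[P+](c1ccccc1)(c1ccccc1)c1ccccc1.[Br-]
Why: Wittig methylenation takes the unhindered methyl ketone only, because the C6 carbonyl is a vinylogous ester next to a quaternary carbon, and low temperature without excess base keeps the α-stereocentre C2 from epimerising before it becomes a non-enolisable allylic carbon.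

**Step 12**
Reactants: 14 (2R,4S,5R,10S)-4-(tert-butyldimethylsilyloxy)-10-methyl-8-(2-methylpropoxy)-2-(prop-1-en-2-yl)spiro[4.5]dec-7-en-6-one
Product: 16 (2R,4S,5S,10S)-4-(tert-butyldimethylsilyloxy)-6,10-dimethyl-2-(prop-1-en-2-yl)spiro[4.5]dec-6-en-8-one, via tertiary carbinol 15 (not isolated)
Conditions: MeLi, CeCl3, THF, −78 to 0 °C; then 1 M HCl, THF, 0 to 23 °C
Reagents that add atoms: methyllithium, [Li]C; water, O
Why: 1,2-Addition of the small, weakly basic organocerium reagent to the hindered C6 carbonyl, followed by acid-induced ionisation, hydration at C8 and loss of isobutanol (Stork–Danheiser enone transposition), moves the carbonyl to C8 and leaves the methyl-bearing C6=C7 alkene without touching any stereocentre of the target.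

**Step 13**
Reactants: 16 (2R,4S,5S,10S)-4-(tert-butyldimethylsilyloxy)-6,10-dimethyl-2-(prop-1-en-2-yl)spiro[4.5]dec-6-en-8-one
Product: 17 (2R,4S,5S,10S)-4-hydroxy-6,10-dimethyl-2-(prop-1-en-2-yl)spiro[4.5]dec-6-en-8-one
Conditions: HF·pyridine, THF, 0 to 23 °C
Reagents that add atoms: none
Why: Fluoride cleavage of the silyl ether in an acidic rather than basic medium never produces a free C4 alkoxide, which avoids vinylogous retro-aldol opening of C4–C5, and it tolerates the enone and the isopropenyl group.

**Step 14**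
Reactants: 17 (2R,4S,5S,10S)-4-hydroxy-6,10-dimethyl-2-(prop-1-en-2-yl)spiro[4.5]dec-6-en-8-one; 18 3-methylbut-2-enoic acid
Product: 19 (2R,4S,5S,10S)-6,10-dimethyl-8-oxo-2-(prop-1-en-2-yl)spiro[4.5]dec-6-en-4-yl 3-methylbut-2-enoate
Conditions: DCC, DMAP, CH2Cl2, 23 to 40 °C
Reagents that add atoms: 3-methylbut-2-enoic acid (18), CC(C)=CC(=O)O
Why: Steglich esterification acylates the hindered C4 hydroxyl through the acylpyridinium ion with retention (the C4–O bond is not broken) and avoids the vinylketene pathway by which the acid chloride with amine bases gives deconjugated ester.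

**Step 15**
Reactants: 19 (2R,4S,5S,10S)-6,10-dimethyl-8-oxo-2-(prop-1-en-2-yl)spiro[4.5]dec-6-en-4-yl 3-methylbut-2-enoate
Product: 20 (2R,4S,5S,9S,10R)-9-acetoxy-6,10-dimethyl-8-oxo-2-(prop-1-en-2-yl)spiro[4.5]dec-6-en-4-yl 3-methylbut-2-enoate
Conditions: Mn(OAc)3, benzene, reflux, Dean–Stark
Reagents that add atoms: manganese triacetate, CC(=O)[O-].CC(=O)[O-].CC(=O)[O-].[Mn+3]
Why: α′-Acetoxylation of an enone with trivalent manganese proceeds through the C8–C9 manganese enolate, whose lower face is screened by the axial C4 branch on C5, so acetate should enter from the other face to give the equatorial acetate trans to the equatorial C10 methyl, which is also the more stable epimer at this enolisable carbon.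

**Compound list**

1 | 5-methylcyclohexane-1,3-dione | CC1CC(=O)CC(=O)C1 | starting material
2 | (±)-5-methyl-3-(2-methylpropoxy)cyclohex-2-en-1-one | CC(C)COC1=CC(=O)CC(C)C1 | intermediate
3 | (S)-5-methyl-3-(2-methylpropoxy)cyclohex-2-en-1-one | CC(C)COC1=CC(=O)C[C@@H](C)C1 | intermediate
4 | (5S,6Z)-6-(hydroxymethylidene)-5-methyl-3-(2-methylpropoxy)cyclohex-2-en-1-one | CC(C)COC1=CC(=O)/C(=C\O)[C@@H](C)C1 | intermediate
5 | allyl methyl carbonate | C=CCOC(=O)OC | starting material
6 | (1R,6S)-6-methyl-4-(2-methylpropoxy)-2-oxo-1-(prop-2-en-1-yl)cyclohex-3-ene-1-carbaldehyde | O=C[C@]1(CC=C)C(=O)C=C(OCC(C)C)C[C@@H]1C | intermediate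
7 | 4,4,5,5-tetramethyl-2-(2-methylprop-2-en-1-yl)-1,3,2-dioxaborolane | C=C(C)CB1OC(C)(C)C(C)(C)O1 | starting material
8 | (5S,6R)-6-[(1S)-1-hydroxy-3-methylbut-3-en-1-yl]-5-methyl-3-(2-methylpropoxy)-6-(prop-2-en-1-yl)cyclohex-2-en-1-one | C=C(C)C[C@H](O)[C@]1(CC=C)C(=O)C=C(OCC(C)C)C[C@@H]1C | intermediate
9 | (5S,6R)-6-[(1S)-1-(tert-butyldimethylsilyloxy)-3-methylbut-3-en-1-yl]-5-methyl-3-(2-methylpropoxy)-6-(prop-2-en-1-yl)cyclohex-2-en-1-one | C=C(C)C[C@H](O[Si](C)(C)C(C)(C)C)[C@]1(CC=C)C(=O)C=C(OCC(C)C)C[C@@H]1C | intermediate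
10 | (4S,5R,10S)-spiro[5.5]undecadienone, route numbering: C2=C11 alkene with methyl on C11, OTBS on C4, C6 ketone, isobutoxy on C8, methyl on C10 | CC1=CC[C@@]2([C@H](C1)O[Si](C)(C)C(C)(C)C)C(=O)C=C(OCC(C)C)C[C@@H]2C | intermediate
11 | (2R,4S,5R,10S,11S)-C2,C11-cis-diol of 10, route numbering | C[C@]1(O)C[C@H](O[Si](C)(C)C(C)(C)C)[C@]2(C[C@H]1O)C(=O)C=C(OCC(C)C)C[C@@H]2C | intermediate
12 | (2R,4S,5R,10S,11S)-C2 methanesulfonate of 11, route numbering | C[C@]1(O)C[C@H](O[Si](C)(C)C(C)(C)C)[C@]2(C[C@H]1OS(C)(=O)=O)C(=O)C=C(OCC(C)C)C[C@@H]2C | intermediate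
13 | (2R,4S,5R,10S)-2-acetyl-4-(tert-butyldimethylsilyloxy)-10-methyl-8-(2-methylpropoxy)spiro[4.5]dec-7-en-6-one | CC(=O)[C@H]1C[C@H](O[Si](C)(C)C(C)(C)C)[C@]2(C1)C(=O)C=C(OCC(C)C)C[C@@H]2C | intermediate
14 | (2R,4S,5R,10S)-4-(tert-butyldimethylsilyloxy)-10-methyl-8-(2-methylpropoxy)-2-(prop-1-en-2-yl)spiro[4.5]dec-7-en-6-one | C=C(C)[C@H]1C[C@H](O[Si](C)(C)C(C)(C)C)[C@]2(C1)C(=O)C=C(OCC(C)C)C[C@@H]2C | intermediate
15 | (2R,4S,5R,10S)-4-(tert-butyldimethylsilyloxy)-6,10-dimethyl-8-(2-methylpropoxy)-2-(prop-1-en-2-yl)spiro[4.5]dec-7-en-6-ol, mixture at C6 | C=C(C)[C@H]1C[C@H](O[Si](C)(C)C(C)(C)C)[C@]2(C1)C(C)(O)C=C(OCC(C)C)C[C@@H]2C | intermediate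
16 | (2R,4S,5S,10S)-4-(tert-butyldimethylsilyloxy)-6,10-dimethyl-2-(prop-1-en-2-yl)spiro[4.5]dec-6-en-8-one | C=C(C)[C@H]1C[C@H](O[Si](C)(C)C(C)(C)C)[C@]2(C1)C(C)=CC(=O)C[C@@H]2C | intermediate
17 | (2R,4S,5S,10S)-4-hydroxy-6,10-dimethyl-2-(prop-1-en-2-yl)spiro[4.5]dec-6-en-8-one | C=C(C)[C@H]1C[C@H](O)[C@]2(C1)C(C)=CC(=O)C[C@@H]2C | intermediate
18 | 3-methylbut-2-enoic acid | CC(C)=CC(=O)O | starting material
19 | (2R,4S,5S,10S)-6,10-dimethyl-8-oxo-2-(prop-1-en-2-yl)spiro[4.5]dec-6-en-4-yl 3-methylbut-2-enoate | C=C(C)[C@H]1C[C@H](OC(=O)C=C(C)C)[C@]2(C1)C(C)=CC(=O)C[C@@H]2C | intermediate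
20 | (2R,4S,5S,9S,10R)-9-acetoxy-6,10-dimethyl-8-oxo-2-(prop-1-en-2-yl)spiro[4.5]dec-6-en-4-yl 3-methylbut-2-enoate | C=C(C)[C@H]1C[C@H](OC(=O)C=C(C)C)[C@]2(C1)C(C)=CC(=O)[C@@H](OC(C)=O)[C@@H]2C | target

Total step count: 15. Longest linear sequence: 15 steps (1 to 20).

**Steps most likely to fail**

Step 5, weak facial discrimination at the C4 aldehyde. The closed allylboration transition state may respond only modestly to the difference between the C1 methylene and the C10 methine. The fallback sets out from 8, whatever its composition at C4, and comes back to 8.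
- The carbinol is oxidised with Dess–Martin periodinane (NaHCO3 buffer, CH2Cl2) to the C4 ketone, the (5R,10S)-β-diketone F1.
- F1 is reduced with Zn(BH4)2 in Et2O at −78 °C.
- Zinc bridges the C4 and C6 carbonyl oxygens and hydride then comes from the side of the C1 methylene, which by the same Newman analysis gives the 4S alcohol.
- C4 is thus set by C–H rather than C–C bond formation, and the vinylogous ester carbonyl is not reduced.

Step 8, poor facial selectivity of the osmylation. If the half-chair with axial C6 reacts as fast as the one with axial C10, oxygen is also delivered syn to C4–O. The fallback sets out from 10 and comes back at 13, and it places C2 under thermodynamic control.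
- The osmylation product is carried on unseparated.
- The lower-face cis-diol F2 is mesylated at C2 to the mesylate F3.
- The preferred chair of F3 again holds the sulfonate equatorial, so the LiClO4/CaCO3 treatment contracts it with inversion to the C2-epimeric methyl ketone F4.
- C2 is then α to a ketone, and DBU in toluene equilibrates F4 with 13.
- In 13 the acetyl group lies on the face of the flat C6 carbonyl rather than on that of the C10 branch and the silyloxy group, so 13 should dominate. Residual F4 is separated and resubmitted.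

Step 15, loss of chemoselectivity in the radical-type oxidation. Possible failures are attack on the isopropenyl or senecioate alkenes, oxidation at the C6 methyl, and incomplete conversion. The fallback sets out from 19 and comes back at 20 by ionic chemistry.
- Kinetic deprotonation at C9 uses LiN(SiMe3)2 (THF, −78 °C).
- The cross-conjugated enolate is oxidised with 2-(phenylsulfonyl)-3-phenyloxaziridine, an oxygen-transfer reagent that leaves alkenes alone. It should approach opposite the axial C4 branch and give the 9-hydroxy enone F5.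
- F5 is acetylated with Ac2O, pyridine and DMAP.

**Further compounds**
F1 | step 5 | (5S,6R)-5-methyl-6-(3-methylbut-3-enoyl)-3-(2-methylpropoxy)-6-(prop-2-en-1-yl)cyclohex-2-en-1-one | C=C(C)CC(=O)[C@]1(CC=C)C(=O)C=C(OCC(C)C)C[C@@H]1C
F2 | step 8 | (2S,4S,5R,10S,11R)-C2,C11-cis-diol of 10 with both hydroxyls syn to C10 and OTBS, route numbering | C[C@@]1(O)C[C@H](O[Si](C)(C)C(C)(C)C)[C@]2(C[C@@H]1O)C(=O)C=C(OCC(C)C)C[C@@H]2C
F3 | step 8 | (2S,4S,5R,10S,11R)-C2 methanesulfonate of F2, route numbering | C[C@@]1(O)C[C@H](O[Si](C)(C)C(C)(C)C)[C@]2(C[C@@H]1OS(C)(=O)=O)C(=O)C=C(OCC(C)C)C[C@@H]2C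
F4 | step 8 | (2S,4S,5R,10S)-2-acetyl-4-(tert-butyldimethylsilyloxy)-10-methyl-8-(2-methylpropoxy)spiro[4.5]dec-7-en-6-one | CC(=O)[C@@H]1C[C@H](O[Si](C)(C)C(C)(C)C)[C@]2(C1)C(=O)C=C(OCC(C)C)C[C@@H]2C
F5 | step 15 | (2R,4S,5S,9S,10R)-9-hydroxy-6,10-dimethyl-8-oxo-2-(prop-1-en-2-yl)spiro[4.5]dec-6-en-4-yl 3-methylbut-2-enoate | C=C(C)[C@H]1C[C@H](OC(=O)C=C(C)C)[C@]2(C1)C(C)=CC(=O)[C@@H](O)[C@@H]2C
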